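**Retrosynthetic overview**

1. Target 21 ⇐ macrocyclic silyl ether 19: the only C–O bond of the target is made last by a 1,3-oxygen transposition (secondary ring carbinol ether to primary allylic ether), which also sets the C1=C2 ring-olefin geometry.
2. 19 ⇐ ynal 18: the single 14-membered ring is closed in the penultimate step by a nickel-catalysed reductive aldehyde–alkyne coupling in the exo mode.
3. 18 ⇐ enoate 11 + alkenyltrifluoroborate 15 (from sulcatone): the lone stereocentre comes from a rhodium/(S)-BINAP 1,4-addition.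
4. 11 ⇐ nerylacetone 1: its methyl ketone becomes the alkyne, its 5Z olefin and its terminal olefin (after oxidation of the E-methyl) become the other two ring olefins.

Assumption: nerylacetone is bought as the single 5Z isomer (CAS 3879-26-3); sulcatone, acetaldehyde N,N-dimethylhydrazone and trimethyl phosphonoacetate are catalogue chemicals.

**Route**

Step 1
Reactants: 1 nerylacetone, (5Z)-6,10-dimethylundeca-5,9-dien-2-one
Product: 4 [(5Z)-6,10-dimethylundeca-5,9-dien-1-yn-1-yl]trimethylsilane, via enol phosphate 2 (not isolated), via lithium acetylide 3 (not isolated)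
Conditions: LiN(i-Pr)2 (1.05 equiv), THF, −78 °C; ClP(O)(OEt)2, −78 °C → rt; LiN(i-Pr)2 (2.3 equiv), −78 °C → rt; Me3SiCl, −78 °C → rt
Reagents that add atoms: chlorotrimethylsilane, C[Si](C)(C)Cl; diethyl chlorophosphate, CCOP(=O)(Cl)OCC (its atoms stay only in intermediate 2)
Why: Negishi one-pot conversion of a methyl ketone into a terminal alkyne (kinetic enolate O-phosphorylation, then base-induced elimination of the enol phosphate), with C-silylation of the acetylide in the same flask; the Z olefin is not touched.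

Step 2
Reactants: 4 [(5Z)-6,10-dimethylundeca-5,9-dien-1-yn-1-yl]trimethylsilane
Product: 5 (2E,6Z)-2,6-dimethyl-11-(trimethylsilyl)undeca-2,6-dien-10-yn-1-ol
Conditions: SeO2 (0.3 equiv), t-BuOOH (70% aq., 3 equiv), salicylic acid (0.1 equiv), CH2Cl2, 0 °C → rt; then NaBH4, MeOH, 0 °C
Reagents that add atoms: tert-butyl hydroperoxide, CC(C)(C)OO
Why: Sharpless SeO2/t-BuOOH allylic oxidation (ene reaction then [2,3]-sigmatropic shift) hydroxylates the E-methyl of the terminal trisubstituted olefin, and NaBH4 returns any over-oxidised enal to the alcohol.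

Step 3
Reactants: 5 (2E,6Z)-2,6-dimethyl-11-(trimethylsilyl)undeca-2,6-dien-10-yn-1-ol
Product: 6 [(5Z,9E)-11-bromo-6,10-dimethylundeca-5,9-dien-1-yn-1-yl]trimethylsilane
Conditions: CBr4, PPh3, CH2Cl2, −20 → 0 °C
Reagents that add atoms: carbon tetrabromide, BrC(Br)(Br)Br
Why: Appel bromination; SN2 displacement of the oxyphosphonium at the primary carbon proceeds at low temperature without allylic shift or loss of olefin geometry.

Step 4
Reactants: 6 [(5Z,9E)-11-bromo-6,10-dimethylundeca-5,9-dien-1-yn-1-yl]trimethylsilane; 7 acetaldehyde N,N-dimethylhydrazone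
Product: 9 (4E,8Z)-4,8-dimethyl-13-(trimethylsilyl)trideca-4,8-dien-12-ynal, via alkylated hydrazone 8 (not isolated)
Conditions: 7, LiN(i-Pr)2, THF, 0 °C; add 6, −78 → 0 °C; then sat. aq. oxalic acid/Et2O, rt
Reagents that add atoms: water, O
Why: Corey–Enders aza-enolate alkylation (SN2 at the primary allylic bromide) followed by mild hydrazone hydrolysis gives a two-carbon homologation straight to the aldehyde.

Step 5
Reactants: 9 (4E,8Z)-4,8-dimethyl-13-(trimethylsilyl)trideca-4,8-dien-12-ynal; 10 trimethyl phosphonoacetate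
Product: 11 methyl (2E,6E,10Z)-6,10-dimethyl-15-(trimethylsilyl)pentadeca-2,6,10-trien-14-ynoate
Conditions: NaH, THF, 0 °C → rt
Reagents that add atoms: none
Why: Horner–Wadsworth–Emmons olefination of an unhindered aliphatic aldehyde gives the E-enoate with high selectivity.

Step 6
Reactants: 12 sulcatone, 6-methylhept-5-en-2-one
Product: 13 6-methylhepta-1,5-dien-2-yl trifluoromethanesulfonate
Conditions: LiN(i-Pr)2, THF, −78 °C; PhNTf2, −78 → 0 °C
Reagents that add atoms: N-phenylbis(trifluoromethanesulfonimide), O=S(=O)(N(c1ccccc1)S(=O)(=O)C(F)(F)F)C(F)(F)F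
Why: kinetic deprotonation of a methyl ketone occurs at the methyl group, and O-triflation of that enolate gives the 1,1-disubstituted alkenyl triflate.

Step 7
Reactants: 13 6-methylhepta-1,5-dien-2-yl trifluoromethanesulfonate
Product: 15 potassium trifluoro(6-methylhepta-1,5-dien-2-yl)borate, via pinacol boronate 14 (not isolated)
Conditions: B2pin2, PdCl2(PPh3)2 (3 mol %, divalent palladium precatalyst), PPh3, KOPh, toluene, 50 °C; then aq. KHF2, MeOH, rt
Reagents that add atoms: bis(pinacolato)diboron, CC1(C)OB(OC1(C)C)B1OC(C)(C)C(C)(C)O1; potassium hydrogen difluoride, [K+].F[H-]F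
Why: Miyaura borylation of an alkenyl triflate, then conversion of the crude pinacol ester with KHF2 into the crystalline, base-free transmetallating trifluoroborate.

Step 8
Reactants: 11 methyl (2E,6E,10Z)-6,10-dimethyl-15-(trimethylsilyl)pentadeca-2,6,10-trien-14-ynoate; 15 potassium trifluoro(6-methylhepta-1,5-dien-2-yl)borate
Product: 17 methyl (3R,6E,10Z)-6,10-dimethyl-3-(6-methylhepta-1,5-dien-2-yl)pentadeca-6,10-dien-14-ynoate, via silylated adduct 16 (not isolated)
Conditions: 15 (2 equiv), [Rh(cod)2]PF6 (3 mol %, monovalent rhodium), (S)-BINAP (3.3 mol %), toluene/H2O 20:1, 105 °C; then K2CO3, MeOH, rt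
Reagents that add atoms: none
Why: Hayashi–Miyaura asymmetric 1,4-addition under base-free trifluoroborate conditions (the silyl cap keeps the alkyne away from the alkenylrhodium); with (S)-BINAP the enoate binds through its α-Si face, so the alkenyl group is delivered to the Re face of C3 and sets 3R, and K2CO3/MeOH then cleaves the C(sp)–Si bond.

Step 9
Reactants: 17 methyl (3R,6E,10Z)-6,10-dimethyl-3-(6-methylhepta-1,5-dien-2-yl)pentadeca-6,10-dien-14-ynoate
Product: 18 (3R,6E,10Z)-6,10-dimethyl-3-(6-methylhepta-1,5-dien-2-yl)pentadeca-6,10-dien-14-ynal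
Conditions: i-Bu2AlH (1.1 equiv), CH2Cl2, −78 °C; aq. potassium sodium tartrate
Reagents that add atoms: none
Why: partial reduction of a methyl ester through the aluminium hemiacetal that is stable at −78 °C; the β-stereocentre cannot epimerise.

Step 10
Reactants: 18 (3R,6E,10Z)-6,10-dimethyl-3-(6-methylhepta-1,5-dien-2-yl)pentadeca-6,10-dien-14-ynal
Product: 19 triethyl{[(5Z,9E,13R)-6,10-dimethyl-2-methylidene-13-(6-methylhepta-1,5-dien-2-yl)cyclotetradeca-5,9-dien-1-yl]oxy}silane (both C1 epimers)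
Conditions: Ni(cod)2 (25 mol %, zerovalent nickel), racemic trans-1,3-bis(2,6-diisopropylphenyl)-4,5-diphenylimidazolinium tetrafluoroborate (25 mol %), KOt-Bu (25 mol %), Et3SiH (5 equiv), THF, rt, slow addition of 18 to 2 mM
Reagents that add atoms: triethylsilane, CC[SiH](CC)CC
Why: nickel/N-heterocyclic carbene reductive aldehyde–alkyne macrocyclisation (oxidative cyclisation to an oxanickelacycle, then Si–H σ-bond metathesis); the very bulky carbene steers C–C bond formation to the internal alkyne carbon, giving the 14-membered ring with an exocyclic methylidene, and the new carbinol centre is formed without control because step 11 erases it.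

Step 11
Reactants: 19 triethyl{[(5Z,9E,13R)-6,10-dimethyl-2-methylidene-13-(6-methylhepta-1,5-dien-2-yl)cyclotetradeca-5,9-dien-1-yl]oxy}silane
Product: 21 [(1E,4R,7E,11Z)-7,11-dimethyl-4-(6-methylhepta-1,5-dien-2-yl)cyclotetradeca-1,7,11-trien-1-yl]methanol, via primary silyl ether 20 (not isolated)
Conditions: Re2O7 (5 mol %, heptavalent rhenium), 4 Å MS, Et2O, −40 → −10 °C; then Bu4NF, THF, 0 °C
Reagents that add atoms: none
Why: Proposed new method: a stereoconvergent, silyl-shuttled rhenium-oxo 1,3-transposition inside a macrocycle; Re2O7 exchanges with the silyl ether to give the allyl perrhenate and Et3SiOReO3, and the perrhenate undergoes a chair-like [3,3] shift that forms the new C–O bond at the exocyclic CH2. With the ring CH2 next to the carbinol pseudo-equatorial, both carbinol epimers converge on the olefin in which that CH2 is trans to CH2O (the target geometry, as in orthoester Claisen routes to trisubstituted olefins). Re-silylation by Et3SiOReO3 traps the less hindered primary oxygen and, with the gain of a trisubstituted ring olefin, drives the equilibrium, and fluoride then frees the alcohol. The closest known reaction type is the Re2O7 or triphenylsilyl perrhenate catalysed 1,3-isomerisation of acyclic allylic alcohols and allylic silyl ethers, which has not been shown on a macrocyclic 2-methylidenecycloalkyl ether or used to set an endocyclic trisubstituted olefin.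

**Compound list**

1 | nerylacetone, (5Z)-6,10-dimethylundeca-5,9-dien-2-one | CC(=O)CC/C=C(/C)CCC=C(C)C | starting material
2 | diethyl (5Z)-6,10-dimethylundeca-1,5,9-trien-2-yl phosphate | C=C(OP(=O)(OCC)OCC)CC/C=C(/C)CCC=C(C)C | intermediate (not isolated)
3 | lithium (5Z)-6,10-dimethylundeca-5,9-dien-1-yn-1-ide | [Li]C#CCC/C=C(/C)CCC=C(C)C | intermediate (not isolated)
4 | [(5Z)-6,10-dimethylundeca-5,9-dien-1-yn-1-yl]trimethylsilane | C[Si](C)(C)C#CCC/C=C(/C)CCC=C(C)C | intermediate
5 | (2E,6Z)-2,6-dimethyl-11-(trimethylsilyl)undeca-2,6-dien-10-yn-1-ol | C[Si](C)(C)C#CCC/C=C(/C)CC/C=C(\C)CO | intermediate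
6 | [(5Z,9E)-11-bromo-6,10-dimethylundeca-5,9-dien-1-yn-1-yl]trimethylsilane | C[Si](C)(C)C#CCC/C=C(/C)CC/C=C(\C)CBr | intermediate
7 | acetaldehyde N,N-dimethylhydrazone | CC=NN(C)C | starting material
8 | (4E,8Z)-4,8-dimethyl-13-(trimethylsilyl)trideca-4,8-dien-12-ynal N,N-dimethylhydrazone | C[Si](C)(C)C#CCC/C=C(/C)CC/C=C(\C)CCC=NN(C)C | intermediate (not isolated)
9 | (4E,8Z)-4,8-dimethyl-13-(trimethylsilyl)trideca-4,8-dien-12-ynal | C[Si](C)(C)C#CCC/C=C(/C)CC/C=C(\C)CCC=O | intermediate
10 | trimethyl phosphonoacetate | COC(=O)CP(=O)(OC)OC | starting material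
11 | methyl (2E,6E,10Z)-6,10-dimethyl-15-(trimethylsilyl)pentadeca-2,6,10-trien-14-ynoate | C[Si](C)(C)C#CCC/C=C(/C)CC/C=C(\C)CC/C=C/C(=O)OC | intermediate
12 | sulcatone, 6-methylhept-5-en-2-one | CC(=O)CCC=C(C)C | starting material
13 | 6-methylhepta-1,5-dien-2-yl trifluoromethanesulfonate | C=C(OS(=O)(=O)C(F)(F)F)CCC=C(C)C | intermediate
14 | 4,4,5,5-tetramethyl-2-(6-methylhepta-1,5-dien-2-yl)-1,3,2-dioxaborolane | C=C(B1OC(C)(C)C(C)(C)O1)CCC=C(C)C | intermediate (not isolated)
15 | potassium trifluoro(6-methylhepta-1,5-dien-2-yl)borate | [K+].F[B-](F)(F)C(=C)CCC=C(C)C | intermediate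
16 | methyl (3R,6E,10Z)-6,10-dimethyl-3-(6-methylhepta-1,5-dien-2-yl)-15-(trimethylsilyl)pentadeca-6,10-dien-14-ynoate | COC(=O)C[C@H](C(=C)CCC=C(C)C)CC/C(C)=C/CC/C(C)=C\CCC#C[Si](C)(C)C | intermediate (not isolated)
17 | methyl (3R,6E,10Z)-6,10-dimethyl-3-(6-methylhepta-1,5-dien-2-yl)pentadeca-6,10-dien-14-ynoate | COC(=O)C[C@H](C(=C)CCC=C(C)C)CC/C(C)=C/CC/C(C)=C\CCC#C | intermediate
18 | (3R,6E,10Z)-6,10-dimethyl-3-(6-methylhepta-1,5-dien-2-yl)pentadeca-6,10-dien-14-ynal | O=CC[C@H](C(=C)CCC=C(C)C)CC/C(C)=C/CC/C(C)=C\CCC#C | intermediate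
19 | triethyl{[(5Z,9E,13R)-6,10-dimethyl-2-methylidene-13-(6-methylhepta-1,5-dien-2-yl)cyclotetradeca-5,9-dien-1-yl]oxy}silane, both C1 epimers | C=C(CCC=C(C)C)[C@H]1CC(O[Si](CC)(CC)CC)C(=C)CC/C=C(/C)CC/C=C(\C)CC1 | intermediate
20 | triethyl{[(1E,4R,7E,11Z)-7,11-dimethyl-4-(6-methylhepta-1,5-dien-2-yl)cyclotetradeca-1,7,11-trien-1-yl]methoxy}silane | C=C(CCC=C(C)C)[C@H]1C/C=C(/CO[Si](CC)(CC)CC)CC/C=C(/C)CC/C=C(\C)CC1 | intermediate (not isolated)
21 | [(1E,4R,7E,11Z)-7,11-dimethyl-4-(6-methylhepta-1,5-dien-2-yl)cyclotetradeca-1,7,11-trien-1-yl]methanol | C=C(CCC=C(C)C)[C@H]1C/C=C(/CO)CC/C=C(/C)CC/C=C(\C)CC1 | target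

**Step count and risks**

Total steps: 11. Longest linear sequence: 9 (steps 1–5 and 8–11).

Most likely to fail:

1. Step 11 (the proposed transposition). The risks are an E/Z mixture at the new ring olefin if the perrhenate equilibrates, and acid-triggered transannular or olefin-migration side reactions. The fallback uses known chemistry, sets out from 19 and comes back at 21. Bu4NF desilylates 19 to the allylic alcohols F1. SOCl2 in Et2O at 0 °C over solid K2CO3 converts them, through the chlorosulfite F2 (not isolated, SNi′ collapse with allylic shift), into the primary allylic chloride F3. CsOAc in DMF gives the acetate F4 by SN2 displacement, and K2CO3 in MeOH releases 21.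

2. Step 10 (nickel macrocyclisation). The risks are alkyne oligomerisation, endo-mode coupling and interference by the other olefins. The fallback sets out from 17 and comes back at 19. Treatment of 17 with 9-iodo-9-borabicyclo[3.3.1]nonane and then AcOH adds HI across the terminal alkyne only and gives the 2-iodoalkene ester F5. i-Bu2AlH at −78 °C gives the iodo-aldehyde F6. An intramolecular Nozaki–Hiyama–Kishi reaction (CrCl2 in excess, NiCl2 1 mol %, DMSO/THF, high dilution) closes the ring to the allylic alcohols F1, which Et3SiCl and imidazole convert into 19.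

3. Step 8 (asymmetric 1,4-addition). The risks are a sluggish 1,1-disubstituted alkenyl transfer, protodeboronation, and lower selectivity on a methyl ester. The fallback replaces catalyst control with an auxiliary, sets out from 11 and comes back at 16, which is desilylated to 17 as in step 8. Me3SnOH in 1,2-dichloroethane hydrolyses 11 to the acid F7. Pivaloyl chloride and Et3N give the mixed pivalic anhydride F8 (not isolated), which acylates lithiated 4-benzyl-1,3-oxazolidin-2-one (whichever enantiomer gives the 3R adduct) to the imide F9. Separately, sulcatone 12 and 2,4,6-triisopropylbenzenesulfonyl hydrazide give the trisylhydrazone F10. A Shapiro reaction (n-BuLi, 2 equiv) gives the alkenyllithium F11, and MgBr2·OEt2 turns it into the alkenylmagnesium bromide F12. With CuBr·SMe2 (monovalent copper) in THF/Me2S at −78 → −20 °C, F12 adds to the chelated s-cis imide on the face away from the benzyl group and gives the 3R adduct F13. MeOMgBr in MeOH cleaves the auxiliary and gives 16.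

**Further compounds**

F1 | step 11 | (5Z,9E,13R)-6,10-dimethyl-2-methylidene-13-(6-methylhepta-1,5-dien-2-yl)cyclotetradeca-5,9-dien-1-ol, both C1 epimers | C=C(CCC=C(C)C)[C@H]1CC(O)C(=C)CC/C=C(/C)CC/C=C(\C)CC1
F2 | step 11 | (5Z,9E,13R)-6,10-dimethyl-2-methylidene-13-(6-methylhepta-1,5-dien-2-yl)cyclotetradeca-5,9-dien-1-yl chlorosulfite | C=C(CCC=C(C)C)[C@H]1CC(OS(Cl)=O)C(=C)CC/C=C(/C)CC/C=C(\C)CC1
F3 | step 11 | (1E,4R,7E,11Z)-1-(chloromethyl)-7,11-dimethyl-4-(6-methylhepta-1,5-dien-2-yl)cyclotetradeca-1,7,11-triene | C=C(CCC=C(C)C)[C@H]1C/C=C(/CCl)CC/C=C(/C)CC/C=C(\C)CC1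
F4 | step 11 | [(1E,4R,7E,11Z)-7,11-dimethyl-4-(6-methylhepta-1,5-dien-2-yl)cyclotetradeca-1,7,11-trien-1-yl]methyl acetate | C=C(CCC=C(C)C)[C@H]1C/C=C(/COC(C)=O)CC/C=C(/C)CC/C=C(\C)CC1
F5 | step 10 | methyl (3R,6E,10Z)-14-iodo-6,10-dimethyl-3-(6-methylhepta-1,5-dien-2-yl)pentadeca-6,10,14-trienoate | COC(=O)C[C@H](C(=C)CCC=C(C)C)CC/C(C)=C/CC/C(C)=C\CCC(I)=C
F6 | step 10 | (3R,6E,10Z)-14-iodo-6,10-dimethyl-3-(6-methylhepta-1,5-dien-2-yl)pentadeca-6,10,14-trienal | O=CC[C@H](C(=C)CCC=C(C)C)CC/C(C)=C/CC/C(C)=C\CCC(I)=C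
F7 | step 8 | (2E,6E,10Z)-6,10-dimethyl-15-(trimethylsilyl)pentadeca-2,6,10-trien-14-ynoic acid | C[Si](C)(C)C#CCC/C=C(/C)CC/C=C(\C)CC/C=C/C(=O)O
F8 | step 8 | (2E,6E,10Z)-6,10-dimethyl-15-(trimethylsilyl)pentadeca-2,6,10-trien-14-ynoic pivalic anhydride | C[Si](C)(C)C#CCC/C=C(/C)CC/C=C(\C)CC/C=C/C(=O)OC(=O)C(C)(C)C
F9 | step 8 | 4-benzyl-3-[(2E,6E,10Z)-6,10-dimethyl-15-(trimethylsilyl)pentadeca-2,6,10-trien-14-ynoyl]-1,3-oxazolidin-2-one, one enantiomer (the SMILES of F9 and F13 omit the configuration of the auxiliary) | C[Si](C)(C)C#CCC/C=C(/C)CC/C=C(\C)CC/C=C/C(=O)N1C(Cc2ccccc2)COC1=O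
F10 | step 8 | N'-(6-methylhept-5-en-2-ylidene)-2,4,6-triisopropylbenzenesulfonohydrazide | CC(CCC=C(C)C)=NNS(=O)(=O)c1c(C(C)C)cc(C(C)C)cc1C(C)C
F11 | step 8 | (6-methylhepta-1,5-dien-2-yl)lithium | [Li]C(=C)CCC=C(C)C
F12 | step 8 | (6-methylhepta-1,5-dien-2-yl)magnesium bromide | Br[Mg]C(=C)CCC=C(C)C
F13 | step 8 | 4-benzyl-3-[(3R,6E,10Z)-6,10-dimethyl-3-(6-methylhepta-1,5-dien-2-yl)-15-(trimethylsilyl)pentadeca-6,10-dien-14-ynoyl]-1,3-oxazolidin-2-one | C[Si](C)(C)C#CCC/C=C(/C)CC/C=C(\C)CC[C@@H](C(=C)CCC=C(C)C)CC(=O)N1C(Cc2ccccc2)COC1=O
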